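The earlier runs and the new flask were generated by integration from invented constants; noise was put on by code.

Start with one division: impurity charged over catalyst charged, for the three flasks below.

in all of them: left-handed substrate 0.80 M; right-handed substrate 0.80 M; free catalyst 1.6 mM

| run | reagent | impurity | remark |
|---|---|---|---|
| spring | 0.88 M | 0.50 mM | run made earlier |
| dawn | 0.88 M | 2 mM | run made earlier |
| flask | 0.880 M | 1.0 mM |  |

- spring (time / d: left-handed product / %): 0.833: 24; 2.50: 32; 4.00: 34; 6.00: 36; 10.0: 36; 12.0: 34; 15.0: 34
- dawn (time / d: left-handed product / %): 0.833: 2; 2.50: 0; 4.00: 0; 6.00: 0; 10.0: 2; 12.0: 1; 15.0: 2

(standard deviation of a reading: 1.5 percentage points)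

- apparent order in reagent when 5.0% of the left-handed substrate and right-handed substrate together are converted (percent change of the rate of making left-handed product for one percent more reagent charged)

- free catalyst is single-handed; left-handed substrate and right-handed substrate are mirror images of each other, charged as a racemate, each of them at the stated concentration
- the analysis behind the earlier runs scatters by 1.5 percentage points, standard deviation
- steps that have been proposed: reagent + free catalyst + left-handed substrate -> free catalyst + left-handed product; reagent + free catalyst + right-handed substrate -> free catalyst + right-handed product; free catalyst + impurity -> spent catalyst A; reagent + free catalyst -> spent catalyst B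
- no earlier run changes the charge of reagent; that part of a forecast is a guess

Call s, the surviving share, the part of the catalyst left free once each impurity has taken one catalyst: s = (catalyst − impurity)/catalyst. Read it as a titration. The spring run has s = 68.8% and reads 34% of left-handed product at 15.0 d. The dawn run has more impurity than catalyst and reads 2% at 15.0 d. For the flask, s = 37.5%.

Now reckon the order. s holds no reagent, so take the rate as proportional to reagent: first answer, order one, and a guess, since no earlier run varies reagent. Go round once: call the look the moment when 5.0% of both substrates together is converted; by then the flask has used x = 0.0800 M of reagent, so the order is cB/(cB − x) = 1.10, with cB the reagent charged. This needs the titration to end before the look, which the readings do not show: they begin at 0.833 d, and the forecast puts the look near 0.1 d.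

The forecast gives 1.1, on this ground: “Reagent-driven catalyst loss and turnover both scale with reagent, so catalyst at fixed conversion does not depend on the charge”.

The flask gives 1.1, with the look at 0.0686 d.

    reagent + free catalyst + left-handed substrate → free catalyst + left-handed product (k = 1.40 /M²/min)
    reagent + free catalyst + right-handed substrate → free catalyst + right-handed product (k = 0.561 /M²/min)
    free catalyst + impurity → spent catalyst A (k = 176 /M/min)
    reagent + free catalyst → spent catalyst B (k = 7.82 × 10⁻⁴ /M/min)

Impurity holds the flask's rate down: with the step of free catalyst and impurity taken away, the rate at the look is 2.79 times the actual one, and 1/s gives 2.67. The run with twice the free catalyst uses s again: with the same impurity the titration reckons 3.67 times as much free catalyst as in the flask, and the rate in that run is 3.86 times the flask's.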